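Two questions stand here: an order round the north-east charge, and the substrate left in the west run.

| flask | substrate | reagent | free catalyst | time |
|---|---|---|---|---|
| north-east | 0.600 M | 0.600 M | 0.0120 M |  |
| south-west | 0.900 M | 0.600 M | 0.0120 M |  |
| west | 0.240 M | 0.240 M | 0.0120 M | 44 min |

| run | time / min | [substrate] / M |
|---|---|---|
| north-east run | 1.8 | 0.537 |
| north-east run | 3.0 | 0.504 |
| north-east run | 5.1 | 0.469 |
| north-east run | 8.8 | 0.388 |
| north-east run | 15 | 0.287 |
| north-east run | 26 | 0.181 |
| north-east run | 44 | 0.113 |
| south-west run | 1.8 | 0.832 |
| south-west run | 3.0 | 0.781 |
| south-west run | 5.1 | 0.709 |
| south-west run | 8.8 | 0.610 |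
| south-west run | 15 | 0.460 |
| south-west run | 26 | 0.335 |
| south-west run | 44 | 0.271 |

(scatter of a reading: 0.005 M)

- apparent order in [substrate] of the starting rate, round the charge of the north-east run (the rate where two percent of its substrate have turned into target) (one fixed amount of target, the same in the runs compared)
- substrate in the west run at 44 min, as a share of the substrate charged

- Overall: substrate + reagent -> target, with free catalyst as catalyst.
- Constant volume, constant temperature.
- What is held in complexes is read along with the free species.
- An order is taken over about fifteen percent of the charge, up and down.

Each substrate turned into target takes one reagent. In the south-west run the reagent is the limiting reagent, so that balance should stop substrate at 33.3% of its charge. But the last south-west reading is 30.1%, so some substrate leaves without reagent.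

The north-east run is charged equally, like the west run, so I read it next. By 8.8 min its substrate is down to 64.7% of the charge. That makes 0.0495 min⁻¹ as the share rate, the natural logarithm of charge over substrate left, divided by the time. But between 26 min and 44 min the north-east share rate is 0.0262 min⁻¹.

I read that drop as a mark of a used flask: with equal charges, any reagent lost elsewhere leaves a substrate without a partner. The west run makes target too, so I don't hold it to the fresh share rate. I take the north-east share rate over the whole run, 0.0379 min⁻¹, and for the west run 44 min then leaves 18.8%.

The forecast says 0.52 and 31%, on the ground that the flask “behaves roughly second order when dilute”. Its share stands above mine, and I take its order as it stands.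

The flask gives 0.35 and 17.8%.

    free catalyst + substrate → catalyst-substrate complex (9.240 M⁻¹ min⁻¹)
    catalyst-substrate complex + reagent → loaded catalyst (10.86 M⁻¹ min⁻¹)
    loaded catalyst → target + free catalyst (4.104 min⁻¹)
    target + reagent → side product (0.2310 M⁻¹ min⁻¹)
    2 substrate → homo dimer (0.01188 M⁻¹ min⁻¹)

The west run's share rate is 0.0392 min⁻¹, less than my 0.0495 min⁻¹, because target and reagent go on to side product, and each reagent lost there leaves a substrate without its partner. With that path taken away, the west run keeps 7.88% of its substrate at 44 min, a share rate of 0.0577 min⁻¹, faster than 0.0392 min⁻¹.

The earlier runs and the new flask were computed for an exercise; the scatter is artificial.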